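**Retrosynthetic overview**
1. Target ⇐ MnO2 oxidation, desilylation and Mitsunobu esterification (inversion at C1) of an erythro epoxy alcohol that already holds both rings.
2. Both rings ⇐ one operation on an acyclic ynal: alkyne hydroboration, boron-to-zinc exchange and catalyst-controlled intramolecular alkenylzinc addition to the enal (C1–C2 bond, 11-membered carbocycle forms first), then in the same flask alkoxide-directed Ti(OiPr)4/t-BuOOH epoxidation of C10=C11 (oxirane forms second).
3. Ynal ⇐ (E)-selective Wittig at C6=C7 between a β-quaternary aldehyde and an α-homoprenyl stabilised ylide; ester → CH2OSiEt3; SeO2 oxidation of the terminal (E)-methyl to the C1 aldehyde.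
4. Aldehyde with the C4 quaternary centre ⇐ geraniol: enantioselective copper-catalysed SN2' alkynylation of geranyl phosphate; vinyl → CH2CHO; prenyl → (E)-tertiary allylic alcohol by hydroxyselenation/selenoxide elimination.
5. No ring exists before the key step.

Assumption: ring locants used throughout are C1 (O-bearing carbon), C2=C3, C4 (quaternary), C5, C6=C7 (C7 carries the CHO/CH2O carbon), C8, C9, C10–C11 (epoxide, C11 carries CH3); a telescoped one-flask sequence counts as one step; chiral catalysts are named by their usual facial preference and the mirror-image catalyst is taken if the sense proves opposite.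

**Route**

Step 1
Reactants: 1 geraniol
Product: 2 geranyl diethyl phosphate
Conditions: ClP(O)(OEt)2, pyridine, CH2Cl2, 0 °C
Reagents that add atoms: diethyl chlorophosphate CCOP(=O)(Cl)OCC
Why: O-phosphorylation of the primary allylic alcohol gives the allylic phosphate leaving group needed for SN2'-selective copper-catalysed allylic substitution, and no stereocentre is formed.

Step 2
Reactants: 2 geranyl diethyl phosphate; 3 trimethylsilylacetylene
Product: 5 (R)-(3-ethenyl-3,7-dimethyloct-6-en-1-yn-1-yl)trimethylsilane, via diisobutyl(trimethylsilylethynyl)aluminium 4 (not isolated)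
Conditions: 3, i-Bu2AlH, Et3N (5 mol%), hexane, 55 °C; then 2, CuCl2·2H2O (5 mol%), chiral sulfonate-bearing imidazolinium salt (5.5 mol%), THF, −15 °C
Reagents that add atoms: none
Why: Enantioselective allylic substitution (SN2') catalysed by CuCl2·2H2O with a chiral sulfonate-bearing N-heterocyclic carbene ligand transfers the alkynyl group from aluminium to the methyl-bearing alkene carbon, so the all-carbon quaternary centre (future C4) is set by the ligand acting on the geometrically pure (E)-alkene.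

Step 3
Reactants: 5 silyl enyne
Product: 8 (R)-3-ethynyl-3,7-dimethyloct-6-en-1-ol, via B-alkyl-9-BBN adduct 6 (not isolated), via silylalkynyl alcohol 7 (not isolated)
Conditions: 9-BBN, THF, 0 °C to rt; then NaOH, H2O2, H2O/MeOH, rt
Reagents that add atoms: hydrogen peroxide OO
Why: Anti-Markovnikov hydroboration–oxidation with bulky 9-BBN is selective for the monosubstituted vinyl group over the trisubstituted alkene and the silylalkyne, the alkaline methanolic work-up also protodesilylates the alkyne, and the quaternary centre is untouched.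

Step 4
Reactants: 8 alkynyl alcohol
Product: 11 (3R,5E)-3-ethynyl-3,7-dimethyloct-5-ene-1,7-diol, via hydroxy selenide 9 (not isolated), via selenoxide 10 (not isolated)
Conditions: N-(phenylseleno)phthalimide, H2O, CSA (cat.), CH2Cl2, rt; then H2O2, pyridine, 0 °C to rt
Reagents that add atoms: water O
Why: Markovnikov hydroxyselenation of the most electron-rich (trisubstituted) alkene followed by selenoxide syn-elimination, which can only run away from the fully substituted carbinol carbon, transposes the alkene to the (E)-tertiary allylic alcohol of the side chain (the transient C–Se stereocentre is destroyed).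

Step 5
Reactants: 11 enyne diol
Product: 12 (3R,5E)-3-ethynyl-7-hydroxy-3,7-dimethyloct-5-enal
Conditions: TEMPO (10 mol%), PhI(OAc)2, CH2Cl2, rt
Reagents that add atoms: none
Why: Oxoammonium (TEMPO/PhI(OAc)2) oxidation converts only the primary alcohol to the aldehyde, the tertiary alcohol having no carbinol hydrogen and the aldehyde having no epimerisable centre.

Step 6
Reactants: 13 ethyl (triphenylphosphoranylidene)acetate; 14 5-bromo-2-methylpent-2-ene
Product: 16 ethyl 6-methyl-2-(triphenylphosphoranylidene)hept-5-enoate, via phosphonium bromide 15 (not isolated)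
Conditions: NaI (cat.), MeCN, 80 °C; then NaOH, H2O/CH2Cl2, rt
Reagents that add atoms: none
Why: C-alkylation of the stabilised ylide by the primary halide (iodide formed in situ, Finkelstein exchange) and deprotonation of the phosphonium salt give the α-alkylated stabilised ylide, with no stereocentre involved.

Step 7
Reactants: 12 hydroxy ynal; 16 α-homoprenyl ylide
Product: 17 ethyl (2E,5R,7E)-5-ethynyl-9-hydroxy-5,9-dimethyl-2-(4-methylpent-3-en-1-yl)deca-2,7-dienoate
Conditions: toluene, 90 °C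
Reagents that add atoms: none
Why: Wittig olefination with an α-branched stabilised ylide gives the (E)-2-alkylalk-2-enoate (ester trans to C5), which is the C6=C7 geometry of the target.

Step 8
Reactants: 17 enoate
Product: 18 (2E,5R,7E)-5-ethynyl-5,9-dimethyl-2-(4-methylpent-3-en-1-yl)deca-2,7-diene-1,9-diol
Conditions: i-Bu2AlH, CH2Cl2, −78 °C
Reagents that add atoms: none
Why: 1,2-Reduction of the α,β-unsaturated ester by diisobutylaluminium hydride at low temperature gives the allylic alcohol without touching the alkyne or the alkenes, and no stereocentre changes.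

Step 9
Reactants: 18 diol
Product: 19 (2E,5R,7E)-5-ethynyl-5,9-dimethyl-2-(4-methylpent-3-en-1-yl)-1,9-bis(triethylsilyloxy)deca-2,7-diene
Conditions: Et3SiOTf, 2,6-lutidine, CH2Cl2, −78 to 0 °C
Reagents that add atoms: triethylsilyl trifluoromethanesulfonate CC[Si](CC)(CC)OS(=O)(=O)C(F)(F)F
Why: Silylation with the silyl triflate protects the primary and the hindered tertiary hydroxyl in one operation, so that neither can later direct epoxidation or quench the organometallics.

Step 10
Reactants: 19 bis-silyl ether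
Product: 21 (2E,6E,9R,11E)-9-ethynyl-2,9,13-trimethyl-13-(triethylsilyloxy)-6-[(triethylsilyloxy)methyl]tetradeca-2,6,11-trienal, via allylic alcohol 20 (not isolated)
Conditions: SeO2 (cat.), t-BuOOH, CH2Cl2, 0 °C to rt; then MnO2, CH2Cl2, rt
Reagents that add atoms: selenium dioxide O=[Se]=O (oxygen transferred, regenerated by tert-butyl hydroperoxide CC(C)(C)OO)
Why: SeO2/t-BuOOH allylic oxidation (ene reaction then [2,3]-sigmatropic shift) attacks the most electron-rich terminal trisubstituted alkene at its (E)-methyl group, the C6=C7 alkene being deactivated by its allylic silyloxy group, and MnO2 takes the allylic alcohol on to the (E)-enal.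

Step 11
Reactants: 21 ynal
Product: 25 (1R,2E,4R,6E,10R,11R)-10,11-epoxy-4,11-dimethyl-4-[(2E)-4-methyl-4-(triethylsilyloxy)pent-2-en-1-yl]-7-[(triethylsilyloxy)methyl]cycloundeca-2,6-dien-1-ol, via alkenylborane 22 (not isolated), via alkenylzinc 23 (not isolated), via zinc alkoxide 24 (not isolated)
Conditions: (c-C6H11)2BH, toluene, 0 °C to rt; added over 6 h to Et2Zn, (+)-MIB (10 mol%), toluene, 0 °C (2 mM); then t-BuOOH, Ti(OiPr)4 (20 mol%), −20 to 0 °C
Reagents that add atoms: tert-butyl hydroperoxide CC(C)(C)OO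
Why: Proposed new method: an asymmetric alkenylzinc macrocyclisation of the Oppolzer type (syn-hydroboration of the terminal alkyne, boron-to-zinc exchange, amino-alcohol-catalysed intramolecular 1,2-addition of the (E)-alkenylzinc to the enal, (+)-MIB directing attack to the Re face so that C1 is R) is run directly into a Walsh-type directed epoxidation in which zinc alkoxide 24, Ti(OiPr)4 and t-BuOOH give a titanium alkoxide–peroxide that transfers oxygen only to the more electron-rich allylic C10=C11 alkene, on the face syn to the C1–O bond in the conformer with C1–H eclipsing the C11 methyl group (1,2-allylic strain), which gives the erythro trans-epoxide (the 11R descriptor of the free alcohol is the same spatial arrangement as 11S in the ester); the closest known reactions are the intermolecular one-pot alkenylzinc addition/directed epoxidation of enals and the alkenylzinc macrocyclisation of ω-alkynals, joined here so that carbocycle and oxirane form in one flask.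

Step 12
Reactants: 25 erythro epoxy alcohol; 26 3-methylbut-2-enoic acid
Product: 27 (1S,2E,4R,6E,10R,11S)-10,11-epoxy-4,11-dimethyl-4-[(2E)-4-methyl-4-(triethylsilyloxy)pent-2-en-1-yl]-7-[(triethylsilyloxy)methyl]cycloundeca-2,6-dien-1-yl 3-methylbut-2-enoate
Conditions: PPh3, DIAD, toluene, 0 °C to rt
Reagents that add atoms: none
Why: Mitsunobu esterification displaces the oxyphosphonium group by the carboxylate in an SN2 step, so C1 is inverted from R to S and the erythro epoxy alcohol becomes the threo ester of the target, SN2' attack at C3 being blocked by the adjacent quaternary carbon.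

Step 13
Reactants: 27 bis-silyl ester
Product: 28 (1S,2E,4R,6E,10R,11S)-10,11-epoxy-4-[(2E)-4-hydroxy-4-methylpent-2-en-1-yl]-7-(hydroxymethyl)-4,11-dimethylcycloundeca-2,6-dien-1-yl 3-methylbut-2-enoate
Conditions: HF·pyridine, pyridine, THF, 0 °C to rt
Reagents that add atoms: none
Why: Fluoride-driven Si–O cleavage under pyridine buffering removes both triethylsilyl ethers without opening the epoxide or cleaving the ester.

Step 14
Reactants: 28 diol ester
Product: 29 (1S,2E,4R,6E,10R,11S)-10,11-epoxy-7-formyl-4-[(2E)-4-hydroxy-4-methylpent-2-en-1-yl]-4,11-dimethylcycloundeca-2,6-dien-1-yl 3-methylbut-2-enoate (CNP0164725.2)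
Conditions: MnO2, CH2Cl2, rt
Reagents that add atoms: none
Why: MnO2 allylic oxidation converts only the primary allylic alcohol to the conjugated aldehyde, the tertiary allylic alcohol having no carbinol hydrogen, and the alkene geometry is retained.

**Compound list**
1 | geraniol, (2E)-3,7-dimethylocta-2,6-dien-1-ol | CC(C)=CCC/C(C)=C/CO | starting material
2 | geranyl diethyl phosphate | CCOP(=O)(OCC)OC/C=C(\C)CCC=C(C)C | intermediate
3 | trimethylsilylacetylene | C#C[Si](C)(C)C | starting material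
4 | diisobutyl[(trimethylsilyl)ethynyl]aluminium | CC(C)C[Al](CC(C)C)C#C[Si](C)(C)C | intermediate
5 | (R)-(3-ethenyl-3,7-dimethyloct-6-en-1-yn-1-yl)trimethylsilane | C[Si](C)(C)C#C[C@](C)(CCC=C(C)C)C=C | intermediate
6 | 9-[(3S)-3-methyl-3-(4-methylpent-3-en-1-yl)-5-(trimethylsilyl)pent-4-yn-1-yl]-9-borabicyclo[3.3.1]nonane (same spatial arrangement as 5) | C[Si](C)(C)C#C[C@](C)(CCC=C(C)C)CCB1C2CCCC1CCC2 | intermediate
7 | (R)-3,7-dimethyl-3-[(trimethylsilyl)ethynyl]oct-6-en-1-ol | C[Si](C)(C)C#C[C@](C)(CCC=C(C)C)CCO | intermediate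
8 | (R)-3-ethynyl-3,7-dimethyloct-6-en-1-ol | C#C[C@](C)(CCC=C(C)C)CCO | intermediate
9 | (3R)-3-ethynyl-3,7-dimethyl-6-(phenylselanyl)octane-1,7-diol (both C6 epimers) | C#C[C@](C)(CCC([Se]c1ccccc1)C(C)(C)O)CCO | intermediate
10 | (3R)-3-ethynyl-3,7-dimethyl-6-(phenylseleninyl)octane-1,7-diol (both C6 epimers) | C#C[C@](C)(CCC([Se](=O)c1ccccc1)C(C)(C)O)CCO | intermediate
11 | (3R,5E)-3-ethynyl-3,7-dimethyloct-5-ene-1,7-diol | C#C[C@](C)(C/C=C/C(C)(C)O)CCO | intermediate
12 | (3R,5E)-3-ethynyl-7-hydroxy-3,7-dimethyloct-5-enal | C#C[C@](C)(C/C=C/C(C)(C)O)CC=O | intermediate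
13 | ethyl (triphenylphosphoranylidene)acetate | CCOC(=O)C=P(c1ccccc1)(c1ccccc1)c1ccccc1 | starting material
14 | 5-bromo-2-methylpent-2-ene | CC(C)=CCCBr | starting material
15 | (1-ethoxy-6-methyl-1-oxohept-5-en-2-yl)triphenylphosphonium bromide | CCOC(=O)C(CCC=C(C)C)[P+](c1ccccc1)(c1ccccc1)c1ccccc1.[Br-] | intermediate
16 | ethyl 6-methyl-2-(triphenylphosphoranylidene)hept-5-enoate | CCOC(=O)C(CCC=C(C)C)=P(c1ccccc1)(c1ccccc1)c1ccccc1 | intermediate
17 | ethyl (2E,5R,7E)-5-ethynyl-9-hydroxy-5,9-dimethyl-2-(4-methylpent-3-en-1-yl)deca-2,7-dienoate | C#C[C@](C)(C/C=C/C(C)(C)O)C/C=C(/C(=O)OCC)CCC=C(C)C | intermediate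
18 | (2E,5R,7E)-5-ethynyl-5,9-dimethyl-2-(4-methylpent-3-en-1-yl)deca-2,7-diene-1,9-diol | C#C[C@](C)(C/C=C/C(C)(C)O)C/C=C(/CO)CCC=C(C)C | intermediate
19 | (2E,5R,7E)-5-ethynyl-5,9-dimethyl-2-(4-methylpent-3-en-1-yl)-1,9-bis(triethylsilyloxy)deca-2,7-diene | C#C[C@](C)(C/C=C/C(C)(C)O[Si](CC)(CC)CC)C/C=C(/CO[Si](CC)(CC)CC)CCC=C(C)C | intermediate
20 | (2E,6E,9R,11E)-9-ethynyl-2,9,13-trimethyl-13-(triethylsilyloxy)-6-[(triethylsilyloxy)methyl]tetradeca-2,6,11-trien-1-ol | C#C[C@](C)(C/C=C/C(C)(C)O[Si](CC)(CC)CC)C/C=C(/CO[Si](CC)(CC)CC)CC/C=C(\C)CO | intermediate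
21 | (2E,6E,9R,11E)-9-ethynyl-2,9,13-trimethyl-13-(triethylsilyloxy)-6-[(triethylsilyloxy)methyl]tetradeca-2,6,11-trienal | C#C[C@](C)(C/C=C/C(C)(C)O[Si](CC)(CC)CC)C/C=C(/CO[Si](CC)(CC)CC)CC/C=C(\C)C=O | intermediate
22 | (E)-alkenyldicyclohexylborane of 21 (C≡CH replaced by (E)-CH=CH–B(c-C6H11)2, boron on the former terminal carbon) | C1CCCCC1B(C1CCCCC1)/C=C/[C@](C)(C/C=C/C(C)(C)O[Si](CC)(CC)CC)C/C=C(/CO[Si](CC)(CC)CC)CC/C=C(\C)C=O | intermediate
23 | (E)-alkenyl(ethyl)zinc of 21 (C≡CH replaced by (E)-CH=CH–ZnEt) | CC[Zn]/C=C/[C@](C)(C/C=C/C(C)(C)O[Si](CC)(CC)CC)C/C=C(/CO[Si](CC)(CC)CC)CC/C=C(\C)C=O | intermediate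
24 | ethylzinc alkoxide of (1R,2E,4R,6E,10E)-4,11-dimethyl-4-[(2E)-4-methyl-4-(triethylsilyloxy)pent-2-en-1-yl]-7-[(triethylsilyloxy)methyl]cycloundeca-2,6,10-trien-1-ol | CC[Zn]O[C@@H]1/C=C/[C@](C)(C/C=C/C(C)(C)O[Si](CC)(CC)CC)C/C=C(/CO[Si](CC)(CC)CC)CC/C=C1\C | intermediate
25 | (1R,2E,4R,6E,10R,11R)-10,11-epoxy-4,11-dimethyl-4-[(2E)-4-methyl-4-(triethylsilyloxy)pent-2-en-1-yl]-7-[(triethylsilyloxy)methyl]cycloundeca-2,6-dien-1-ol (erythro; ring carbons C5 and C8 cis on C6=C7) | O[C@@H]1/C=C/[C@](C)(C/C=C/C(C)(C)O[Si](CC)(CC)CC)C/C=C(/CO[Si](CC)(CC)CC)CC[C@H]2O[C@]12C | intermediate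
26 | 3-methylbut-2-enoic acid | CC(C)=CC(=O)O | starting material
27 | (1S,2E,4R,6E,10R,11S)-10,11-epoxy-4,11-dimethyl-4-[(2E)-4-methyl-4-(triethylsilyloxy)pent-2-en-1-yl]-7-[(triethylsilyloxy)methyl]cycloundeca-2,6-dien-1-yl 3-methylbut-2-enoate | CC(C)=CC(=O)O[C@H]1/C=C/[C@](C)(C/C=C/C(C)(C)O[Si](CC)(CC)CC)C/C=C(/CO[Si](CC)(CC)CC)CC[C@H]2O[C@]12C | intermediate
28 | (1S,2E,4R,6E,10R,11S)-10,11-epoxy-4-[(2E)-4-hydroxy-4-methylpent-2-en-1-yl]-7-(hydroxymethyl)-4,11-dimethylcycloundeca-2,6-dien-1-yl 3-methylbut-2-enoate | CC(C)=CC(=O)O[C@H]1/C=C/[C@](C)(C/C=C/C(C)(C)O)C/C=C(/CO)CC[C@H]2O[C@]12C | intermediate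
29 | (1S,2E,4R,6E,10R,11S)-10,11-epoxy-7-formyl-4-[(2E)-4-hydroxy-4-methylpent-2-en-1-yl]-4,11-dimethylcycloundeca-2,6-dien-1-yl 3-methylbut-2-enoate (CNP0164725.2) | CC(C)=CC(=O)O[C@H]1/C=C/[C@](C)(C/C=C/C(C)(C)O)C/C=C(/C=O)CC[C@H]2O[C@]12C | target

**Step count and risks**
Total step count: 14. Longest linear sequence: 13 (steps 1–5 and 7–14, from geraniol); step 6 is the one-step side branch.

Steps most likely to fail:

Step 11. The 11-membered ring may close poorly, and the face or site selectivity of the in-flask epoxidation in the macrocyclic alkoxide is predicted from acyclic models, not measured. The fallback sets out from 19 and comes back at 25. Hydrozirconation–iodination of the alkyne (Cp2Zr(H)Cl, THF, then I2) gives (2E,5R,7E)-5-[(E)-2-iodoethenyl]-5,9-dimethyl-2-(4-methylpent-3-en-1-yl)-1,9-bis(triethylsilyloxy)deca-2,7-diene F4. The SeO2/t-BuOOH then MnO2 oxidation of step 10 gives (2E,6E,9R,11E)-9-[(E)-2-iodoethenyl]-2,9,13-trimethyl-13-(triethylsilyloxy)-6-[(triethylsilyloxy)methyl]tetradeca-2,6,11-trienal F5. A Nozaki–Hiyama–Kishi macrocyclisation (CrCl2, NiCl2 (cat.), DMSO/THF, high dilution, with a chiral sulfonamide ligand on chromium or separation of the C1 epimers) gives (1R,2E,4R,6E,10E)-4,11-dimethyl-4-[(2E)-4-methyl-4-(triethylsilyloxy)pent-2-en-1-yl]-7-[(triethylsilyloxy)methyl]cycloundeca-2,6,10-trien-1-ol F6. Hydroxyl-directed epoxidation with VO(acac)2/t-BuOOH then gives 25.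

Step 12. SN2 displacement at a carbinol flanked by a fully substituted epoxide carbon, with a weakly acidic pronucleophile, may be slow or leak into ionisation. The fallback sets out from 25 and comes back at 27. Dess–Martin oxidation gives (2E,4R,6E,10R,11S)-10,11-epoxy-4,11-dimethyl-4-[(2E)-4-methyl-4-(triethylsilyloxy)pent-2-en-1-yl]-7-[(triethylsilyloxy)methyl]cycloundeca-2,6-dien-1-one F7. Reagent-controlled 1,2-reduction with a CBS oxazaborolidine and catecholborane (catalyst enantiomer chosen to give the 1S carbinol) gives the threo alcohol (1S,2E,4R,6E,10R,11R)-10,11-epoxy-4,11-dimethyl-4-[(2E)-4-methyl-4-(triethylsilyloxy)pent-2-en-1-yl]-7-[(triethylsilyloxy)methyl]cycloundeca-2,6-dien-1-ol F8. Acylation with 3-methylbut-2-enoyl chloride (from 26 and oxalyl chloride), DMAP, pyridine, with retention, gives 27.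

Step 2. Enantioselectivity and alkynyl-versus-isobutyl transfer with the silylalkynyl aluminium reagent on this substrate are not assured. The fallback sets out from 1 and comes back at 5. Sharpless asymmetric epoxidation (L-(+)-diethyl tartrate, Ti(OiPr)4, t-BuOOH, 4 Å sieves, CH2Cl2, −20 °C) gives (2S,3S)-2,3-epoxygeraniol F1. Opening at the tertiary carbon with inversion by Et2Al–C≡C–SiMe3 (from the lithium acetylide of 3 and Et2AlCl, toluene) gives (2R,3S)-3,7-dimethyl-3-[(trimethylsilyl)ethynyl]oct-6-ene-1,2-diol F2. NaIO4 cleavage gives (S)-2-methyl-2-(4-methylpent-3-en-1-yl)-4-(trimethylsilyl)but-3-ynal F3. Methylenation with Ph3P=CH2 gives 5.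

**Further compounds**
F1 | step 2 | (2S,3S)-2,3-epoxygeraniol, [(2S,3S)-3-methyl-3-(4-methylpent-3-en-1-yl)oxiran-2-yl]methanol | OC[C@@H]1O[C@]1(CCC=C(C)C)C
F2 | step 2 | (2R,3S)-3,7-dimethyl-3-[(trimethylsilyl)ethynyl]oct-6-ene-1,2-diol | C[Si](C)(C)C#C[C@@]([C@@H](O)CO)(CCC=C(C)C)C
F3 | step 2 | (S)-2-methyl-2-(4-methylpent-3-en-1-yl)-4-(trimethylsilyl)but-3-ynal | C[Si](C)(C)C#C[C@@](C=O)(CCC=C(C)C)C
F4 | step 11 | (2E,5R,7E)-5-[(E)-2-iodoethenyl]-5,9-dimethyl-2-(4-methylpent-3-en-1-yl)-1,9-bis(triethylsilyloxy)deca-2,7-diene | I/C=C/[C@](C)(C/C=C/C(C)(C)O[Si](CC)(CC)CC)C/C=C(/CO[Si](CC)(CC)CC)CCC=C(C)C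
F5 | step 11 | (2E,6E,9R,11E)-9-[(E)-2-iodoethenyl]-2,9,13-trimethyl-13-(triethylsilyloxy)-6-[(triethylsilyloxy)methyl]tetradeca-2,6,11-trienal | I/C=C/[C@](C)(C/C=C/C(C)(C)O[Si](CC)(CC)CC)C/C=C(/CO[Si](CC)(CC)CC)CC/C=C(\C)C=O
F6 | step 11 | (1R,2E,4R,6E,10E)-4,11-dimethyl-4-[(2E)-4-methyl-4-(triethylsilyloxy)pent-2-en-1-yl]-7-[(triethylsilyloxy)methyl]cycloundeca-2,6,10-trien-1-ol | O[C@@H]1/C=C/[C@](C)(C/C=C/C(C)(C)O[Si](CC)(CC)CC)C/C=C(/CO[Si](CC)(CC)CC)CC/C=C1\C
F7 | step 12 | (2E,4R,6E,10R,11S)-10,11-epoxy-4,11-dimethyl-4-[(2E)-4-methyl-4-(triethylsilyloxy)pent-2-en-1-yl]-7-[(triethylsilyloxy)methyl]cycloundeca-2,6-dien-1-one | O=C1/C=C/[C@](C)(C/C=C/C(C)(C)O[Si](CC)(CC)CC)C/C=C(/CO[Si](CC)(CC)CC)CC[C@H]2O[C@]12C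
F8 | step 12 | (1S,2E,4R,6E,10R,11R)-10,11-epoxy-4,11-dimethyl-4-[(2E)-4-methyl-4-(triethylsilyloxy)pent-2-en-1-yl]-7-[(triethylsilyloxy)methyl]cycloundeca-2,6-dien-1-ol | O[C@H]1/C=C/[C@](C)(C/C=C/C(C)(C)O[Si](CC)(CC)CC)C/C=C(/CO[Si](CC)(CC)CC)CC[C@H]2O[C@]12C
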